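**Plan**

- Retrosynthesis: remove the N-Boc group, then open ring C of the flavone at C4a–C4, C4–C3 and O1–C2 (back to an iodo-resorcinol, CO and phenylacetylene), then the C–I bond. Next cut the piperidine C3–C4 bond, then N–C2, then the cinnamyl C=C back to an aryl aldehyde.
- Enabling feature: the piperidine is the only saturated ring, its C3–C6 are unsubstituted CH2 groups and C2 is a benzylic carbon on nitrogen. The C3–C4 bond can therefore be made as an alkene from a vinyl group on C2 and a but-3-enyl group on N.
- Forward: the aryl aldehyde is extended to a cinnamyl carbonate, allylic amination joins N to C2, and metathesis closes the piperidine. Hydrogenation then frees a symmetric resorcinol (the future ring A), onto which ring C is annulated last, before N-deprotection.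
- Stereochemistry: the single stereocentre (C2 of the piperidine, R) is set by ligand control in the iridium-catalysed allylic amination. It is not a reacting centre in any later step.

Key step: step 8

Remark: the sense of induction in step 6 is assigned by analogy with simple (E)-cinnamyl carbonates, for which the (Ra,Rc,Rc) phosphoramidite series should deliver (R)-1-arylallylamines; the aryl group here has the same CIP rank as phenyl, so the descriptor carries over.

**Route**

Step 1
Reactants: 1 2,4,6-trihydroxybenzaldehyde
Product: 2 2,6-dihydroxy-4-methoxybenzaldehyde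
Conditions: MeI (1.05 equiv), NaHCO3 (1.2 equiv), DMF, 35 °C
Reagents that add atoms: iodomethane, CI
Why: Williamson O-methylation under weak-base control, in which the 4-hydroxyl is the most acidic and the least hindered and is not engaged in the hydrogen bond to the formyl oxygen, so one equivalent of iodomethane should alkylate it preferentially, as in the classical partial methylation of acylphloroglucinols.

Step 2
Reactants: 2 2,6-dihydroxy-4-methoxybenzaldehyde
Product: 4 2,6-bis(benzyloxy)-4-methoxybenzaldehyde, via mono-benzyl ether 3 (not isolated)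
Conditions: BnBr (2.5 equiv), K2CO3 (3 equiv), DMF, 60 °C
Reagents that add atoms: benzyl bromide, BrCc1ccccc1
Why: Williamson etherification with excess benzyl bromide in warm DMF should alkylate both ortho hydroxyls, including the hydrogen-bonded one, to give the symmetric aldehyde.

Step 3
Reactants: 4 2,6-bis(benzyloxy)-4-methoxybenzaldehyde; 5 triethyl phosphonoacetate
Product: 6 ethyl (2E)-3-[2,6-bis(benzyloxy)-4-methoxyphenyl]prop-2-enoate
Conditions: NaH, THF, 0 °C → reflux
Reagents that add atoms: none
Why: Horner–Wadsworth–Emmons olefination with a stabilised phosphonate anion should give the E-cinnamate, with warming to compensate for the hindered, electron-rich aldehyde.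

Step 4
Reactants: 6 ethyl (2E)-3-[2,6-bis(benzyloxy)-4-methoxyphenyl]prop-2-enoate
Product: 8 (2E)-3-[2,6-bis(benzyloxy)-4-methoxyphenyl]prop-2-en-1-ol, via enal 7 (not isolated)
Conditions: i-Bu2AlH (2.5 equiv), CH2Cl2, −78 → 0 °C; aq. potassium sodium tartrate
Reagents that add atoms: none
Why: Hydride 1,2-reduction of the conjugated ester by i-Bu2AlH should proceed through the enal to the allylic alcohol without touching the alkene or the benzyl ethers, and the non-acidic work-up protects the easily ionised cinnamyl alcohol.

Step 5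
Reactants: 8 (2E)-3-[2,6-bis(benzyloxy)-4-methoxyphenyl]prop-2-en-1-ol
Product: 9 (2E)-3-[2,6-bis(benzyloxy)-4-methoxyphenyl]prop-2-en-1-yl methyl carbonate
Conditions: ClCO2Me, pyridine, CH2Cl2, 0 °C
Reagents that add atoms: methyl chloroformate, COC(=O)Cl
Why: O-acylation of the primary allylic alcohol with a chloroformate should give the carbonate leaving group for allylic substitution, and the product is kept base-buffered (Et3N-deactivated silica) because the electron-rich cinnamyl system ionises easily.

Step 6
Reactants: 9 (2E)-3-[2,6-bis(benzyloxy)-4-methoxyphenyl]prop-2-en-1-yl methyl carbonate; 10 but-3-en-1-amine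
Product: 11 (1R)-1-[2,6-bis(benzyloxy)-4-methoxyphenyl]-N-(but-3-en-1-yl)prop-2-en-1-amine
Conditions: [Ir(cod)Cl]2 (2 mol %), (Ra,Rc,Rc)-O,O'-(1,1'-binaphthyl-2,2'-diyl) N,N-bis[1-(2-methoxyphenyl)ethyl]phosphoramidite (4 mol %), 10 (3 equiv), THF, rt
Reagents that add atoms: none
Why: Iridium-catalysed branched-selective asymmetric allylic amination, in which the cyclometalated iridium phosphoramidite complex ionises the carbonate to an allyl complex and the primary amine attacks the aryl-bearing terminus, the (Ra,Rc,Rc) ligand setting the new stereocentre as R while excess amine limits double allylation.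

Step 7
Reactants: 11 (1R)-1-[2,6-bis(benzyloxy)-4-methoxyphenyl]-N-(but-3-en-1-yl)prop-2-en-1-amine
Product: 12 tert-butyl N-(but-3-en-1-yl)-N-[(1R)-1-[2,6-bis(benzyloxy)-4-methoxyphenyl]prop-2-en-1-yl]carbamate
Conditions: Boc2O (1.5 equiv), THF, 50 °C
Reagents that add atoms: di-tert-butyl dicarbonate, CC(C)(C)OC(=O)OC(=O)OC(C)(C)C
Why: Carbamate formation (Boc protection) of the hindered secondary amine should proceed on warming and removes the basicity of nitrogen, which would otherwise bind ruthenium in the next step.

Step 8
Reactants: 12 tert-butyl N-(but-3-en-1-yl)-N-[(1R)-1-[2,6-bis(benzyloxy)-4-methoxyphenyl]prop-2-en-1-yl]carbamate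
Product: 13 tert-butyl (2R)-2-[2,6-bis(benzyloxy)-4-methoxyphenyl]-5,6-dihydro-2H-pyridine-1-carboxylate
Conditions: second-generation Grubbs catalyst RuCl2(=CHPh)(H2IMes)(PCy3) (5 mol %), 1,4-benzoquinone (10 mol %), CH2Cl2 (0.01 M), 40 °C
Reagents that add atoms: none
Why: Ring-closing olefin metathesis of an N-acyl diene, the standard route to 2-substituted 1,2,5,6-tetrahydropyridines: the ruthenium benzylidene first exchanges onto the unhindered but-3-enyl terminus, the resulting alkylidene adds to the C2 vinyl group in a (2+2) cycloaddition, and cycloreversion of the ruthenacyclobutane forms the C3=C4 bond and releases ethene. The piperidine ring is closed by joining the two terminal alkene carbons of a 1,7-diene, an unstrained six-membered closure driven by dilution and loss of ethene. No new stereocentre arises, and the R centre at C2 comes unchanged from step 6. The selectivity needed is ring closure over oligomerisation and over double-bond migration: the carbamate keeps nitrogen off ruthenium and its rotamers hold the two alkenes close, while 1,4-benzoquinone intercepts ruthenium hydrides that would otherwise move C3=C4 toward C2 and erase the allylic benzylic stereocentre. The bulky 2,6-bis(benzyloxy)aryl group sits on C2 outside the forming bond, so it only slows engagement of the vinyl group and loading should occur at the butenyl end.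

Step 9
Reactants: 13 tert-butyl (2R)-2-[2,6-bis(benzyloxy)-4-methoxyphenyl]-5,6-dihydro-2H-pyridine-1-carboxylate
Product: 16 tert-butyl (2R)-2-(2,6-dihydroxy-4-methoxyphenyl)piperidine-1-carboxylate, via saturated bis-benzyl ether 14 (not isolated), via mono-benzyl ether 15 (not isolated)
Conditions: H2 (1 atm), 10% Pd/C, EtOAc–MeOH, rt
Reagents that add atoms: none
Why: Heterogeneous hydrogenation over Pd/C should first saturate the cis ring alkene and then cleave both O-benzyl groups by hydrogenolysis, while the carbamate-bearing benzylic C–N bond resists cleavage under neutral conditions and a good hydrogen supply keeps alkene migration toward C2 from competing, so the stereocentre is carried through.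

Step 10
Reactants: 16 tert-butyl (2R)-2-(2,6-dihydroxy-4-methoxyphenyl)piperidine-1-carboxylate
Product: 17 tert-butyl (2R)-2-(2,6-dihydroxy-3-iodo-4-methoxyphenyl)piperidine-1-carboxylate
Conditions: NIS (1.0 equiv), CH2Cl2, −40 → 0 °C, dark
Reagents that add atoms: N-iodosuccinimide, O=C1CCC(=O)N1I
Why: Electrophilic aromatic iodination, in which the two free ring positions are each activated by three oxygen donors and are interchanged by rotation about the aryl–C2 bond, so one equivalent of reagent at low temperature should give a single mono-iodide under neutral conditions that spare the carbamate and the acid-sensitive benzylic C–N bond.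

Step 11
Reactants: 17 tert-butyl (2R)-2-(2,6-dihydroxy-3-iodo-4-methoxyphenyl)piperidine-1-carboxylate; 18 phenylacetylene
Product: 20 tert-butyl (2R)-2-(7-hydroxy-5-methoxy-4-oxo-2-phenyl-4H-chromen-8-yl)piperidine-1-carboxylate, via aryl ynone 19 (not isolated)
Conditions: PdCl2(dppf) (5 mol %), CO (20 bar), Et2NH, 100 °C
Reagents that add atoms: carbon monoxide, [C-]#[O+]
Why: Palladium-catalysed carbonylative Sonogashira-type heteroannulation of an o-iodophenol with a terminal alkyne, in which oxidative addition of the C–I bond to zerovalent palladium, CO insertion and alkynyl transfer give the ynone, and the secondary amine base steers the only hydroxyl ortho to the acyl group into 6-endo oxa-Michael closure of ring C instead of 5-exo closure to an aurone.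

Step 12
Reactants: 20 tert-butyl (2R)-2-(7-hydroxy-5-methoxy-4-oxo-2-phenyl-4H-chromen-8-yl)piperidine-1-carboxylate
Product: 22 7-hydroxy-5-methoxy-2-phenyl-8-[(2R)-piperidin-2-yl]-4H-chromen-4-one, via carbamic acid 21 (not isolated)
Conditions: CF3CO2H–CH2Cl2 (1:4), 0 °C → rt; aq. NaHCO3 to pH 8
Reagents that add atoms: none
Why: Acidolysis of the tert-butyl carbamate (loss of the tert-butyl cation as 2-methylpropene, then decarboxylation of the carbamic acid) should free the amine, and because the flavone carbonyl is protonated in this medium ring A is too electron-poor for the benzylic C–N bond to ionise, so C2 should stay R.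

**Compound list**

1 | 2,4,6-trihydroxybenzaldehyde | O=Cc1c(O)cc(O)cc1O | starting material
2 | 2,6-dihydroxy-4-methoxybenzaldehyde | COc1cc(O)c(C=O)c(O)c1 | intermediate
3 | 2-(benzyloxy)-6-hydroxy-4-methoxybenzaldehyde | COc1cc(O)c(C=O)c(OCc2ccccc2)c1 | intermediate
4 | 2,6-bis(benzyloxy)-4-methoxybenzaldehyde | COc1cc(OCc2ccccc2)c(C=O)c(OCc2ccccc2)c1 | intermediate
5 | triethyl phosphonoacetate | CCOC(=O)CP(=O)(OCC)OCC | starting material
6 | ethyl (2E)-3-[2,6-bis(benzyloxy)-4-methoxyphenyl]prop-2-enoate | CCOC(=O)/C=C/c1c(OCc2ccccc2)cc(OC)cc1OCc1ccccc1 | intermediate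
7 | (2E)-3-[2,6-bis(benzyloxy)-4-methoxyphenyl]prop-2-enal | O=C/C=C/c1c(OCc2ccccc2)cc(OC)cc1OCc1ccccc1 | intermediate
8 | (2E)-3-[2,6-bis(benzyloxy)-4-methoxyphenyl]prop-2-en-1-ol | OC/C=C/c1c(OCc2ccccc2)cc(OC)cc1OCc1ccccc1 | intermediate
9 | (2E)-3-[2,6-bis(benzyloxy)-4-methoxyphenyl]prop-2-en-1-yl methyl carbonate | COC(=O)OC/C=C/c1c(OCc2ccccc2)cc(OC)cc1OCc1ccccc1 | intermediate
10 | but-3-en-1-amine | C=CCCN | starting material
11 | (1R)-1-[2,6-bis(benzyloxy)-4-methoxyphenyl]-N-(but-3-en-1-yl)prop-2-en-1-amine | COc1cc(OCc2ccccc2)c([C@H](NCCC=C)C=C)c(OCc2ccccc2)c1 | intermediate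
12 | tert-butyl N-(but-3-en-1-yl)-N-[(1R)-1-[2,6-bis(benzyloxy)-4-methoxyphenyl]prop-2-en-1-yl]carbamate | COc1cc(OCc2ccccc2)c([C@H](N(CCC=C)C(=O)OC(C)(C)C)C=C)c(OCc2ccccc2)c1 | intermediate
13 | tert-butyl (2R)-2-[2,6-bis(benzyloxy)-4-methoxyphenyl]-5,6-dihydro-2H-pyridine-1-carboxylate | COc1cc(OCc2ccccc2)c([C@H]2C=CCCN2C(=O)OC(C)(C)C)c(OCc2ccccc2)c1 | intermediate
14 | tert-butyl (2R)-2-[2,6-bis(benzyloxy)-4-methoxyphenyl]piperidine-1-carboxylate | COc1cc(OCc2ccccc2)c([C@H]2CCCCN2C(=O)OC(C)(C)C)c(OCc2ccccc2)c1 | intermediate
15 | tert-butyl (2R)-2-[2-(benzyloxy)-6-hydroxy-4-methoxyphenyl]piperidine-1-carboxylate | COc1cc(O)c([C@H]2CCCCN2C(=O)OC(C)(C)C)c(OCc2ccccc2)c1 | intermediate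
16 | tert-butyl (2R)-2-(2,6-dihydroxy-4-methoxyphenyl)piperidine-1-carboxylate | COc1cc(O)c([C@H]2CCCCN2C(=O)OC(C)(C)C)c(O)c1 | intermediate
17 | tert-butyl (2R)-2-(2,6-dihydroxy-3-iodo-4-methoxyphenyl)piperidine-1-carboxylate | COc1cc(O)c([C@H]2CCCCN2C(=O)OC(C)(C)C)c(O)c1I | intermediate
18 | phenylacetylene | C#Cc1ccccc1 | starting material
19 | tert-butyl (2R)-2-[2,6-dihydroxy-4-methoxy-3-(3-phenylprop-2-ynoyl)phenyl]piperidine-1-carboxylate | COc1cc(O)c([C@H]2CCCCN2C(=O)OC(C)(C)C)c(O)c1C(=O)C#Cc1ccccc1 | intermediate
20 | tert-butyl (2R)-2-(7-hydroxy-5-methoxy-4-oxo-2-phenyl-4H-chromen-8-yl)piperidine-1-carboxylate | COc1cc(O)c([C@H]2CCCCN2C(=O)OC(C)(C)C)c2oc(-c3ccccc3)cc(=O)c12 | intermediate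
21 | (2R)-2-(7-hydroxy-5-methoxy-4-oxo-2-phenyl-4H-chromen-8-yl)piperidine-1-carboxylic acid | COc1cc(O)c([C@H]2CCCCN2C(=O)O)c2oc(-c3ccccc3)cc(=O)c12 | intermediate
22 | 7-hydroxy-5-methoxy-2-phenyl-8-[(2R)-piperidin-2-yl]-4H-chromen-4-one | COc1cc(O)c([C@H]2CCCCN2)c2oc(-c3ccccc3)cc(=O)c12 | target

**Step count**

Total steps: 12
Longest linear sequence: 12 steps (1 → 22)

**Steps most likely to fail**

Step 6 (allylic amination). The amine may attack the unsubstituted allyl terminus, and facial control may erode because the two ortho benzyloxy groups crowd the aryl-bearing terminus. Uncatalysed ionisation of the very electron-rich carbonate could also feed a racemic background reaction. The fallback sets out from 4 and comes back to the route at 11. Condensation of 4 with (S)-2-methylpropane-2-sulfinamide (Ti(OEt)4, THF, 60 °C) should give the sulfinyl aldimine (S)-N-[(E)-[2,6-bis(benzyloxy)-4-methoxyphenyl]methylidene]-2-methylpropane-2-sulfinamide F1. Vinylmagnesium bromide in CH2Cl2 at −78 °C should add through a chair-like, magnesium-bridged transition state to give (S)-N-[(1R)-1-[2,6-bis(benzyloxy)-4-methoxyphenyl]prop-2-en-1-yl]-2-methylpropane-2-sulfinamide F2, with R at carbon under auxiliary control. Brief treatment with HCl in MeOH at 0 °C should remove the sulfinyl group and give (1R)-1-[2,6-bis(benzyloxy)-4-methoxyphenyl]prop-2-en-1-amine F3. Mono-N-alkylation of this α-branched amine with 4-bromobut-1-ene (K2CO3, catalytic sodium iodide, MeCN, 60 °C) should then give 11.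

Step 11 (carbonylative annulation). The hindered, electron-rich aryl iodide may be reduced to the arene, or alkynylated without CO uptake and then closed to a benzofuran. Diethylamine may intercept the acylpalladium species, or closure may go 5-exo. The fallback sets out from 17 and comes back to the route at 20. Stille coupling of 17 with tributyl(1-ethoxyvinyl)stannane (Pd(PPh3)4, toluene, 100 °C) should give the enol ether tert-butyl (2R)-2-[3-(1-ethoxyethenyl)-2,6-dihydroxy-4-methoxyphenyl]piperidine-1-carboxylate F4. Dilute aqueous HCl on work-up should hydrolyse it to the methyl ketone tert-butyl (2R)-2-(3-acetyl-2,6-dihydroxy-4-methoxyphenyl)piperidine-1-carboxylate F5. C-benzoylation of its lithium polyanion (LiN(SiMe3)2, 4.5 equiv, THF, −78 °C, then benzoyl chloride, 1 equiv), a one-flask Baker–Venkataraman equivalent, should give the 1,3-diketone tert-butyl (2R)-2-[2,6-dihydroxy-4-methoxy-3-(3-oxo-3-phenylpropanoyl)phenyl]piperidine-1-carboxylate F6. Acid cyclodehydration in AcOH with a little HCl should close ring C to 20; any carbamate lost at this point only anticipates step 12.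

Step 1 (selective methylation). Alkylation may run on to a second hydroxyl or occur at an ortho hydroxyl, leaving a mixture of methyl ethers that is hard to separate. This fallback cannot branch from 1; it sets out from commercial 5-methoxybenzene-1,3-diol F7 and comes back to the route at 2. Protection of both hydroxyls (MOMCl, i-Pr2NEt, CH2Cl2) should give 1-methoxy-3,5-bis(methoxymethoxy)benzene F8. Directed ortho-lithiation at the position between the two methoxymethyl ethers (n-BuLi, TMEDA, THF, 0 °C) and formylation with DMF should give 4-methoxy-2,6-bis(methoxymethoxy)benzaldehyde F9. HCl in MeOH at rt should then remove both acetals to give 2, with the methyl ether position fixed by the starting material.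

**Further compounds**

F1 | step 6 | (S)-N-[(E)-[2,6-bis(benzyloxy)-4-methoxyphenyl]methylidene]-2-methylpropane-2-sulfinamide | CC(C)(C)[S@](=O)/N=C/c1c(OCc2ccccc2)cc(OC)cc1OCc1ccccc1
F2 | step 6 | (S)-N-[(1R)-1-[2,6-bis(benzyloxy)-4-methoxyphenyl]prop-2-en-1-yl]-2-methylpropane-2-sulfinamide | CC(C)(C)[S@](=O)N[C@H](C=C)c1c(OCc2ccccc2)cc(OC)cc1OCc1ccccc1
F3 | step 6 | (1R)-1-[2,6-bis(benzyloxy)-4-methoxyphenyl]prop-2-en-1-amine | N[C@H](C=C)c1c(OCc2ccccc2)cc(OC)cc1OCc1ccccc1
F4 | step 11 | tert-butyl (2R)-2-[3-(1-ethoxyethenyl)-2,6-dihydroxy-4-methoxyphenyl]piperidine-1-carboxylate | CCOC(=C)c1c(OC)cc(O)c([C@H]2CCCCN2C(=O)OC(C)(C)C)c1O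
F5 | step 11 | tert-butyl (2R)-2-(3-acetyl-2,6-dihydroxy-4-methoxyphenyl)piperidine-1-carboxylate | COc1cc(O)c([C@H]2CCCCN2C(=O)OC(C)(C)C)c(O)c1C(C)=O
F6 | step 11 | tert-butyl (2R)-2-[2,6-dihydroxy-4-methoxy-3-(3-oxo-3-phenylpropanoyl)phenyl]piperidine-1-carboxylate | COc1cc(O)c([C@H]2CCCCN2C(=O)OC(C)(C)C)c(O)c1C(=O)CC(=O)c1ccccc1
F7 | step 1 | 5-methoxybenzene-1,3-diol | COc1cc(O)cc(O)c1
F8 | step 1 | 1-methoxy-3,5-bis(methoxymethoxy)benzene | COCOc1cc(OC)cc(OCOC)c1
F9 | step 1 | 4-methoxy-2,6-bis(methoxymethoxy)benzaldehyde | COCOc1cc(OC)cc(OCOC)c1C=O
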